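The rate constants were set for the occasion, and the outcome is calculated.

Time is dropped as the variable, and conversion of substrate takes its place.

substrate 0.020 M; reagent 0.0600 M; free catalyst 20 µM; impurity 13 µM

    substrate + free catalyst → free catalyst + intermediate (k1 = 5930 M⁻¹ s⁻¹)
    2 free catalyst ⇌ resting dimer, settled at all times (K2 = 7.22 × 10⁶ M⁻¹)
    free catalyst + impurity → spent catalyst (k3 = 56100 M⁻¹ s⁻¹)
    reagent + free catalyst + intermediate → free catalyst + product (k4 = 2750 M⁻² s⁻¹)

- apparent order in free catalyst when 5.0 % of the substrate are converted (percent change of the rate of making product for one percent more free catalyst charged)

The steps that make intermediate, spend catalyst and make product each carry one factor of free catalyst, concentration C, so C falls out of the ratio of any two of their rates. Dividing the impurity rate by the substrate rate and integrating in closed form gives the rule: the fraction of impurity left is the fraction of substrate left raised to the power s, where s = 9.46, the rate constant of the impurity step over that of the substrate step, a selectivity factor.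

At 5.0 % conversion, 61.6 % of the impurity therefore remains, so 5.00 µM of catalyst has become spent catalyst. That leaves T = 15.0 µM of catalyst units in free catalyst and resting dimer, two units per dimer. The fast balance then gives C = 0.985 µM, and at that point T rises 29.5 units per unit of C. The product rate is proportional to reagent, intermediate and C, so the order is the charge over C, divided by that slope: 0.689.

The weak link is the assumption that reagent, intermediate and spent catalyst stay put when the charge rises. With C gone from the ratios, each of them has the same value at a given conversion for this charge and for a charge one percent higher, so the added catalyst goes into T. The link holds, and 0.689 stands.

The forecast gives 0.69, within 0.64 to 0.74, matching this reckoning, on the grounds that “Substrate, impurity and intermediate all react in proportion to free catalyst”.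

The simulation gives 0.69. At that conversion, reached at 0.136 min, the share of the catalyst that is spent catalyst reads 25.0 %. At 70.0 % conversion, s leaves 0.00113 % of the impurity, so T falls to 7.00 µM and C to 0.662 µM. Counting intermediate in proportion to conversion, the rate over that at 5.0 % comes to 9.41, against 9.2 in this flask.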